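**Strategy.** Locants: oxolane O1, C2 (trimethoxyphenyl-bearing), C3 (CH2OH-bearing), C4, C5; Cα is the exocyclic carbinol carbon. The route hinges on disconnecting C3–C4. The CH2OH carbon on C3 and ring carbon C5 on C4 are both read as former ester carbonyls. Each end of the bond is therefore an ester α-carbon, a donor, and two donors can only be united by taking out two electrons. The C2 and Cα oxygens (later O1 and the free hydroxyl) are clamped by a diisopropylsilylene unit. Oxidation of the derived bis-enolate creates C3–C4, a sacrificial seven-membered dioxasilepane and both missing stereocentres at once. The precursor is the mixed silaketal of an (R)-tert-butyl and an (S)-methyl 3-aryl-3-hydroxypropanoate.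

Key step: step 5

**Remarks on the chemistry**
- The target is read as (2R,3S,4R,αS), with the three ring substituents mutually trans. About C3–C4 this is the erythro (meso-like) series. On the seven-membered ring the two esters must therefore be cis to each other and each trans to the aryl next to it. This requires an (R)-carbinol on the C2 side and an (S)-carbinol on the Cα side.
- Precursor design:
  - The methyl ester sits on the C4 half because its carbonyl becomes C5, which is reduced first.
  - The tert-butyl ester sits on the C3 half because it resists self-condensation, LiBH4 and lactonisation.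
  - Diisopropylsilylene is chosen because smaller bridges would not survive amide base and hydride, and a di-tert-butyl bridge cannot be installed stepwise on two secondary carbinols.
  - Both enolates carry a β-silyloxy leaving group, so the bis-enolate is handled as a species with a lifetime of minutes.
- Assumption: LiN(iPr)2 in THF gives the enolates with the ester alkoxy group cis to the carbinol carbon. This geometry vanishes in the product and only adds to the allylic strain.

**Step 1**
Reactants: 1 tert-butyl acetate; 2 3,4,5-trimethoxybenzoyl chloride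
Product: 4 tert-butyl 3-oxo-3-(3,4,5-trimethoxyphenyl)propanoate, via lithium enolate of tert-butyl acetate 3 (not isolated)
Conditions: 1 (2.1 equiv), LiN(iPr)2 (2.2 equiv), THF, −78 °C; then 2 (1.0 equiv), −78 → 0 °C; aq. NH4Cl
Reagents that add atoms: none
Why: Crossed Claisen condensation (C-acylation of a preformed lithium ester enolate by a non-enolisable aroyl chloride), in which the second equivalent of 3 deprotonates the more acidic β-keto ester as it forms and so stops double acylation.

**Step 2**
Reactants: 4 tert-butyl 3-oxo-3-(3,4,5-trimethoxyphenyl)propanoate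
Product: 5 tert-butyl (3R)-3-hydroxy-3-(3,4,5-trimethoxyphenyl)propanoate
Conditions: [RuCl(p-cymene)((S)-SEGPHOS)]Cl (0.5 mol %), H2 (30 bar), EtOH, 50 °C
Reagents that add atoms: none
Why: Noyori asymmetric hydrogenation of a β-keto ester, in which the substrate chelates ruthenium through ketone and ester oxygens and the (S)-biaryl diphosphine directs hydride to the face that gives, for aroylacetates, the (R)-carbinol, the future C2.

**Step 3**
Reactants: 6 methyl 3-(3,4-dimethoxyphenyl)-3-oxopropanoate
Product: 7 methyl (3S)-3-(3,4-dimethoxyphenyl)-3-hydroxypropanoate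
Conditions: [RuCl(p-cymene)((R)-SEGPHOS)]Cl (0.5 mol %), H2 (30 bar), MeOH, 50 °C
Reagents that add atoms: none
Why: The same Noyori asymmetric hydrogenation with the antipodal ligand delivers hydride to the opposite face and should give the (S)-carbinol, the future Cα.

**Step 4**
Reactants: 7 methyl (3S)-3-(3,4-dimethoxyphenyl)-3-hydroxypropanoate; 8 dichlorodiisopropylsilane; 5 tert-butyl (3R)-3-hydroxy-3-(3,4,5-trimethoxyphenyl)propanoate
Product: 10 mixed silaketal, methyl (3S)-3-({[(1R)-3-tert-butoxy-3-oxo-1-(3,4,5-trimethoxyphenyl)propoxy]diisopropylsilyl}oxy)-3-(3,4-dimethoxyphenyl)propanoate, via chlorosilane 9 (not isolated)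
Conditions: 7 added slowly to 8 (1.05 equiv), imidazole (1.1 equiv), CH2Cl2, −20 → 0 °C; then 5 (0.95 equiv), imidazole (1.5 equiv), DMAP (0.1 equiv), 0 °C → rt
Reagents that add atoms: dichlorodiisopropylsilane (8, also listed as reactant), CC(C)[Si](Cl)(Cl)C(C)C
Why: Stepwise O-silylation (mixed silaketal formation): after one chloride is replaced by a secondary benzylic alkoxide, the remaining Si–Cl bond between two isopropyl groups reacts much more slowly, so 9 builds up and is consumed only when 5 and the nucleophilic catalyst arrive, and both carbinols keep their C–O bonds and configuration.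

**Step 5**
Reactants: 10 mixed silaketal
Product: 12 5-tert-butyl 6-methyl (4R,5R,6S,7S)-7-(3,4-dimethoxyphenyl)-2,2-diisopropyl-4-(3,4,5-trimethoxyphenyl)-1,3,2-dioxasilepane-5,6-dicarboxylate, via dilithium bis-enolate 11 (not isolated)
Conditions: 10 added to LiN(iPr)2 (2.3 equiv), THF (0.02 M), −78 °C, 15–20 min; anhydrous CuBr2 (2.5 equiv), −78 → −40 °C; AcOH/THF at −78 °C, then aq. NH4Cl/NH3
Reagents that add atoms: none
Why: Proposed new method: twofold deprotonation gives bis-enolate 11; divalent copper removes one electron from one enolate, the resulting α-ester radical (free or copper-bound) adds to the C=C of the neighbouring enolate, and a second electron transfer from the ketyl-type adduct finishes the succinate. The closest known reaction types are the CuBr2 dimerisation of lithium ester enolates, ring-closing oxidative couplings of diester bis-enolates and oxidative couplings of silicon-linked bis(enol ethers); none has been run across an O–Si–O bridge joining the two β-carbinol oxygens, hence the label. The one new ring, the 1,3,2-dioxasilepane, closes 7-exo-trig, since the carboxyl carbon of the attacked enolate stays outside the ring. C3 is set by C2 and C4 by Cα: allylic 1,3-strain turns each benzylic C–H into the plane of its enolate, which puts the bridging oxygen on one face and the aryl group on the other, and the short bridge lets the partner carbon arrive only on the oxygen-bearing face, so each ester should end trans to the adjacent aryl (the opposite sense to chelate-controlled alkylation of β-hydroxy ester dianions) and, with the (R,S)-bridge, the two esters cis to each other. Hetero- over homo-coupling is secured by the bridge and by dilution, and oxidation of the enolates in preference to the methoxyarenes by their far lower oxidation potential. Survival of the β-silyloxy enolates against E1cB loss of silanolate is sought through lithium counter-ions, inverse addition at −78 °C, a lifetime of minutes and a cold acidic quench, the measures that also keep β-oxygenated ester enolates alive in Ireland–Claisen practice.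

**Step 6**
Reactants: 12 dioxasilepane diester
Product: 13 tert-butyl (4R,5R,6R,7S)-7-(3,4-dimethoxyphenyl)-6-(hydroxymethyl)-2,2-diisopropyl-4-(3,4,5-trimethoxyphenyl)-1,3,2-dioxasilepane-5-carboxylate
Conditions: LiBH4 (2.5 equiv), Et2O/THF, 0 °C → rt; cold aq. NH4Cl
Reagents that add atoms: none
Why: Chemoselective ester reduction: LiBH4 reduces the methyl ester but leaves the far more hindered tert-butyl ester, the silaketal and the arenes alone, the masked carbinols cannot undergo retro-aldol cleavage, and the weakly basic medium should not epimerise C3 or C4.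

**Step 7**
Reactants: 13 primary alcohol
Product: 14 tert-butyl (4R,5R,6R,7S)-7-(3,4-dimethoxyphenyl)-2,2-diisopropyl-6-[(methylsulfonyloxy)methyl]-4-(3,4,5-trimethoxyphenyl)-1,3,2-dioxasilepane-5-carboxylate
Conditions: MsCl (1.3 equiv), Et3N (2 equiv), CH2Cl2, 0 °C
Reagents that add atoms: methanesulfonyl chloride, CS(=O)(=O)Cl
Why: Standard mesylation of the only free hydroxyl group, which makes C5 the electrophile without touching a stereocentre.

**Step 8**
Reactants: 14 mesylate
Product: 16 tert-butyl (2R,3R,4R)-4-[(S)-(3,4-dimethoxyphenyl)(hydroxy)methyl]-2-(3,4,5-trimethoxyphenyl)oxolane-3-carboxylate, via diol mesylate 15 (not isolated)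
Conditions: Bu4NF/AcOH (1:1, 3 equiv), THF, 0 °C → rt, then 40 °C
Reagents that add atoms: none
Why: Fluoride desilylation followed by intramolecular Williamson ether synthesis (5-exo-tet): only the C2 hydroxyl can reach C5 through a five-membered transition state (the Cα hydroxyl could only form an oxetane), C2 keeps its C–O bond and configuration, and the acetic acid buffer keeps the medium too weakly basic for retro-aldol cleavage at C2–C3, epimerisation at C3 or lactonisation of the Cα hydroxyl onto the tert-butyl ester.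

**Step 9**
Reactants: 16 oxolane ester
Product: 17 [(2R,3S,4R)-4-[(S)-(3,4-dimethoxyphenyl)(hydroxy)methyl]-2-(3,4,5-trimethoxyphenyl)oxolan-3-yl]methanol (target)
Conditions: LiAlH4 (3 equiv), THF, 0 °C → rt; H2O, aq. NaOH, H2O
Reagents that add atoms: none
Why: LiAlH4 reduction of an ester to the primary alcohol, with ring ether, aryl ethers and the deprotonated carbinol inert, reduction faster than enolisation, and C3 already in the favoured all-trans arrangement.

**Compound list**
1 | tert-butyl acetate | CC(=O)OC(C)(C)C | starting material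
2 | 3,4,5-trimethoxybenzoyl chloride | COc1cc(C(=O)Cl)cc(OC)c1OC | starting material
3 | lithium enolate of tert-butyl acetate | [Li+].C=C([O-])OC(C)(C)C | intermediate
4 | tert-butyl 3-oxo-3-(3,4,5-trimethoxyphenyl)propanoate | COc1cc(C(=O)CC(=O)OC(C)(C)C)cc(OC)c1OC | intermediate
5 | tert-butyl (3R)-3-hydroxy-3-(3,4,5-trimethoxyphenyl)propanoate | O[C@H](CC(=O)OC(C)(C)C)c1cc(OC)c(OC)c(OC)c1 | intermediate
6 | methyl 3-(3,4-dimethoxyphenyl)-3-oxopropanoate | COC(=O)CC(=O)c1ccc(OC)c(OC)c1 | starting material
7 | methyl (3S)-3-(3,4-dimethoxyphenyl)-3-hydroxypropanoate | COC(=O)C[C@H](O)c1ccc(OC)c(OC)c1 | intermediate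
8 | dichlorodiisopropylsilane | CC(C)[Si](Cl)(Cl)C(C)C | starting material
9 | methyl (3S)-3-[(chlorodiisopropylsilyl)oxy]-3-(3,4-dimethoxyphenyl)propanoate | COC(=O)C[C@H](O[Si](Cl)(C(C)C)C(C)C)c1ccc(OC)c(OC)c1 | intermediate
10 | diisopropylsilylene-bridged (S)-methyl / (R)-tert-butyl 3-aryl-3-oxypropanoates (key-step precursor) | COC(=O)C[C@H](O[Si](C(C)C)(C(C)C)O[C@H](CC(=O)OC(C)(C)C)c1cc(OC)c(OC)c(OC)c1)c1ccc(OC)c(OC)c1 | intermediate
11 | dilithium bis-enolate of 10 (ester alkoxy group cis to the carbinol carbon in each enolate) | [Li+].[Li+].CO/C([O-])=C\[C@H](O[Si](C(C)C)(C(C)C)O[C@H](/C=C(/[O-])OC(C)(C)C)c1cc(OC)c(OC)c(OC)c1)c1ccc(OC)c(OC)c1 | intermediate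
12 | 5-tert-butyl 6-methyl (4R,5R,6S,7S)-7-(3,4-dimethoxyphenyl)-2,2-diisopropyl-4-(3,4,5-trimethoxyphenyl)-1,3,2-dioxasilepane-5,6-dicarboxylate (key-step product) | COC(=O)[C@H]1[C@@H](C(=O)OC(C)(C)C)[C@H](c2cc(OC)c(OC)c(OC)c2)O[Si](C(C)C)(C(C)C)O[C@@H]1c1ccc(OC)c(OC)c1 | intermediate
13 | tert-butyl (4R,5R,6R,7S)-7-(3,4-dimethoxyphenyl)-6-(hydroxymethyl)-2,2-diisopropyl-4-(3,4,5-trimethoxyphenyl)-1,3,2-dioxasilepane-5-carboxylate | OC[C@H]1[C@@H](C(=O)OC(C)(C)C)[C@H](c2cc(OC)c(OC)c(OC)c2)O[Si](C(C)C)(C(C)C)O[C@@H]1c1ccc(OC)c(OC)c1 | intermediate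
14 | tert-butyl (4R,5R,6R,7S)-7-(3,4-dimethoxyphenyl)-2,2-diisopropyl-6-[(methylsulfonyloxy)methyl]-4-(3,4,5-trimethoxyphenyl)-1,3,2-dioxasilepane-5-carboxylate | CS(=O)(=O)OC[C@H]1[C@@H](C(=O)OC(C)(C)C)[C@H](c2cc(OC)c(OC)c(OC)c2)O[Si](C(C)C)(C(C)C)O[C@@H]1c1ccc(OC)c(OC)c1 | intermediate
15 | tert-butyl (2R,3R,4S)-4-(3,4-dimethoxyphenyl)-4-hydroxy-2-[(R)-hydroxy(3,4,5-trimethoxyphenyl)methyl]-3-[(methylsulfonyloxy)methyl]butanoate | CS(=O)(=O)OC[C@H]([C@H](O)c1ccc(OC)c(OC)c1)[C@@H](C(=O)OC(C)(C)C)[C@@H](O)c1cc(OC)c(OC)c(OC)c1 | intermediate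
16 | tert-butyl (2R,3R,4R)-4-[(S)-(3,4-dimethoxyphenyl)(hydroxy)methyl]-2-(3,4,5-trimethoxyphenyl)oxolane-3-carboxylate | COc1ccc([C@@H](O)[C@H]2CO[C@@H](c3cc(OC)c(OC)c(OC)c3)[C@@H]2C(=O)OC(C)(C)C)cc1OC | intermediate
17 | [(2R,3S,4R)-4-[(S)-(3,4-dimethoxyphenyl)(hydroxy)methyl]-2-(3,4,5-trimethoxyphenyl)oxolan-3-yl]methanol | COc1ccc([C@@H](O)[C@H]2CO[C@@H](c3cc(OC)c(OC)c(OC)c3)[C@@H]2CO)cc1OC | target

**Total step count:** 9. **Longest linear sequence:** 8 (steps 1, 2, 4, 5, 6, 7, 8, 9).

**Steps most likely to fail**

**1. Step 5.**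
What may go wrong:
- β-elimination of silanolate from either enolate before oxidation, which cuts the bridge;
- incomplete facial control at C3 or C4;
- intermolecular coupling;
- epimerisation of the new succinate by residual base.

Fallback (known chemistry only; sets out from 2, comes back at 15). The succinate core is taken ready-made, and the two aryl-bearing carbons are attached one after the other by carbonyl chemistry.
- Rosenmund reduction of 2 (H2, Pd/BaSO4, 2,6-lutidine, THF) gives 3,4,5-trimethoxybenzaldehyde F1.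
- The dibutylboron enolate of (R)-4-benzyl-3-(4-methoxy-4-oxobutanoyl)oxazolidin-2-one is formed (Bu2BOTf, iPr2NEt, CH2Cl2, −78 → 0 °C) and added to F1 in an Evans syn-aldol reaction. The new C2 oxygen then closes onto the methyl ester. This gives the 2,3-trans lactone imide F2, with C2 and C3 set by the auxiliary.
- LiOH/H2O2 releases the lactone acid F3.
- Boc2O, DMAP and tBuOH convert it into the lactone tert-butyl ester F4.
- The lactone CH2 is deprotonated kinetically (LiN(SiMe3)2, 2.1 equiv, THF, −78 °C) and C-acylated with 3,4-dimethoxybenzoyl chloride anti to the C3 ester. This gives the keto lactone F5.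
- Noyori–Ikariya transfer hydrogenation (RuCl(p-cymene)[(S,S)-TsDPEN], HCO2H/Et3N) sets (S)-Cα under catalyst control and gives the hydroxy lactone F6.
- LiBH4 (THF, 0 °C) opens the lactone but not the tert-butyl ester, giving the triol F7.
- MsCl (1.0 equiv), 2,4,6-collidine, CH2Cl2, −20 °C sulfonylates only the primary hydroxyl to give 15, which closes to 16 on warming with Et3N.

**2. Step 6.**
What may go wrong:
- attack of the newly formed C5 alkoxide on the neighbouring cis tert-butyl ester (lactonisation followed by over-reduction);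
- attack of the same alkoxide on silicon (migration of the bridge to the primary oxygen);
- slow hydride delivery to a crowded ester.

Fallback (sets out from 12, comes back at 13). No alkoxide is generated.
- Me3SnOH (1,2-dichloroethane, 70 °C) cleaves only the methyl ester to the mono acid F8.
- BH3·SMe2 (THF, 0 °C → rt) reduces the carboxylic acid selectively through acyloxyborane intermediates and leaves the tert-butyl ester and silaketal intact, giving 13.

**3. Step 8.**
What may go wrong:
- interception of the sulfonate by acetate or fluoride before ring closure;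
- participation of the ester carbonyl at C5;
- retro-aldol cleavage if the buffer is exhausted.

Fallback (sets out from 13, comes back at 16). The leaving group is activated instead of the nucleophile.
- Appel iodination of 13 (I2, PPh3, imidazole, CH2Cl2, 0 °C) gives the iodide F9.
- Desilylation on the acidic side (HF·pyridine with extra pyridine, THF, 0 °C) gives the iodo diol F10.
- Halophilic activation with Ag2O (CH2Cl2, rt, dark) closes the C2 hydroxyl onto C5 without ever forming a basic alkoxide, giving 16.

**Further compounds**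
F1 | step 5 | 3,4,5-trimethoxybenzaldehyde | COc1cc(C=O)cc(OC)c1OC
F2 | step 5 | (4R)-4-benzyl-3-[(2R,3R)-5-oxo-2-(3,4,5-trimethoxyphenyl)oxolane-3-carbonyl]-1,3-oxazolidin-2-one | O=C1C[C@@H](C(=O)N2[C@H](Cc3ccccc3)COC2=O)[C@H](c2cc(OC)c(OC)c(OC)c2)O1
F3 | step 5 | (2R,3R)-5-oxo-2-(3,4,5-trimethoxyphenyl)oxolane-3-carboxylic acid | O=C1C[C@@H](C(=O)O)[C@H](c2cc(OC)c(OC)c(OC)c2)O1
F4 | step 5 | tert-butyl (2R,3R)-5-oxo-2-(3,4,5-trimethoxyphenyl)oxolane-3-carboxylate | O=C1C[C@@H](C(=O)OC(C)(C)C)[C@H](c2cc(OC)c(OC)c(OC)c2)O1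
F5 | step 5 | tert-butyl (2R,3R,4S)-4-(3,4-dimethoxybenzoyl)-5-oxo-2-(3,4,5-trimethoxyphenyl)oxolane-3-carboxylate | COc1ccc(C(=O)[C@H]2C(=O)O[C@@H](c3cc(OC)c(OC)c(OC)c3)[C@@H]2C(=O)OC(C)(C)C)cc1OC
F6 | step 5 | tert-butyl (2R,3R,4S)-4-[(S)-(3,4-dimethoxyphenyl)(hydroxy)methyl]-5-oxo-2-(3,4,5-trimethoxyphenyl)oxolane-3-carboxylate | COc1ccc([C@@H](O)[C@H]2C(=O)O[C@@H](c3cc(OC)c(OC)c(OC)c3)[C@@H]2C(=O)OC(C)(C)C)cc1OC
F7 | step 5 | tert-butyl (2R,3R,4S)-4-(3,4-dimethoxyphenyl)-4-hydroxy-3-(hydroxymethyl)-2-[(R)-hydroxy(3,4,5-trimethoxyphenyl)methyl]butanoate | OC[C@H]([C@H](O)c1ccc(OC)c(OC)c1)[C@@H](C(=O)OC(C)(C)C)[C@@H](O)c1cc(OC)c(OC)c(OC)c1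
F8 | step 6 | (4S,5S,6R,7R)-6-(tert-butoxycarbonyl)-4-(3,4-dimethoxyphenyl)-2,2-diisopropyl-7-(3,4,5-trimethoxyphenyl)-1,3,2-dioxasilepane-5-carboxylic acid | OC(=O)[C@H]1[C@@H](C(=O)OC(C)(C)C)[C@H](c2cc(OC)c(OC)c(OC)c2)O[Si](C(C)C)(C(C)C)O[C@@H]1c1ccc(OC)c(OC)c1
F9 | step 8 | tert-butyl (4R,5R,6S,7S)-7-(3,4-dimethoxyphenyl)-6-(iodomethyl)-2,2-diisopropyl-4-(3,4,5-trimethoxyphenyl)-1,3,2-dioxasilepane-5-carboxylate | IC[C@H]1[C@@H](C(=O)OC(C)(C)C)[C@H](c2cc(OC)c(OC)c(OC)c2)O[Si](C(C)C)(C(C)C)O[C@@H]1c1ccc(OC)c(OC)c1
F10 | step 8 | tert-butyl (2R,3S,4S)-4-(3,4-dimethoxyphenyl)-4-hydroxy-2-[(R)-hydroxy(3,4,5-trimethoxyphenyl)methyl]-3-(iodomethyl)butanoate | IC[C@H]([C@H](O)c1ccc(OC)c(OC)c1)[C@@H](C(=O)OC(C)(C)C)[C@@H](O)c1cc(OC)c(OC)c(OC)c1
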